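**Plan**
- Numbering (daucane): C1 quaternary C–CH3, C2/C3 CH2, C4 isopropyl carbinol, C5 ring-fusion CH, C6 benzoate carbon, C7=C8(CH3), C9 ketone, C10 carbinol; β is the face of the C1 methyl.
- Retrosynthesis: functional-group changes lead back to a trans-fused hydroazulen-10-one, in which C1–C5 and C8–C9 are cut together. This is possible because the seven-membered ring holds carbonyl-level C10 beside quaternary C1 (C1–C10–C9 = oxyallyl cation) facing a C5=C6–C7=C8 diene, with C2–C3–C4 as the tether.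
- C1–C6, with the C1 methyl and the C4 isopropyl carbinol, are the six ring carbons of (S)-terpinen-4-ol opened by ozonolysis between C1 and C6. C7 and C8(+CH3) are added to the aldehyde arm, C10/C9 to the ketone arm.
- Forward: chain assembly (steps 1–6); both rings in one step, five-membered through C1–C5 and seven-membered through C8–C9 (step 7); then α-epoxide at C6–C7, carbonyl transposition C10→C9, epoxide opening to the γ-hydroxy enone, benzoate, desilylation.
- Stereochemistry: C4 from terpinen-4-ol; C5 and C1 in the cycloaddition (diene face anti to the C4 isopropyl, trans fusion); C6 by epoxidation anti to the β methyls; C10 by hydroboration anti to the C1 and C8 methyls.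

Key step: step 7

Remarks on the chemistry:
- (S)-(+)-Terpinen-4-ol is assumed to be bought in high enantiomeric purity; no step touches C4.
- The carbinol carbon keeps its spatial arrangement throughout. Its CIP label changes from S to R at compound 11 only because the dienyl group outranks isopropyl, so the cycloaddition precursor 15 is (6R).
- Commercial compounds that supply carbon atoms to the target are numbered; other reagents are named in the steps.

**Step 1**
Reactants: 1 (S)-terpinen-4-ol
Product: 2 triethyl{[(1S)-4-methyl-1-(propan-2-yl)cyclohex-3-en-1-yl]oxy}silane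
Conditions: Et3SiOTf, 2,6-lutidine, CH2Cl2, 0 °C
Reagents that add atoms: triethylsilyl trifluoromethanesulfonate, CC[Si](CC)(CC)OS(=O)(=O)C(F)(F)F
Why: Silyl triflate with a hindered pyridine base silylates tertiary alcohols (silyl ether formation); the ether prevents hemiketal formation after ring cleavage and later screens the β face near C6.

**Step 2**
Reactants: 2 triethylsilyl ether of terpinen-4-ol
Product: 4 (3S)-6-oxo-3-(propan-2-yl)-3-(triethylsilyloxy)heptanal, via secondary ozonide 3 (not isolated)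
Conditions: O3, CH2Cl2, −78 °C; then PPh3, −78 °C to rt
Reagents that add atoms: ozone, [O-][O+]=O
Why: Ozonolysis of the only alkene with reductive work-up gives the methyl ketone (C1) and the aldehyde (C6) directly, and the quaternary C4 is not involved.

**Step 3**
Reactants: 4 keto aldehyde; 5 iodoform
Product: 6 (5S,7E)-8-iodo-5-(propan-2-yl)-5-(triethylsilyloxy)oct-7-en-2-one
Conditions: CrCl2, THF, 0 °C to rt
Reagents that add atoms: iodoform, IC(I)I
Why: Takai iodo-olefination converts aldehydes into (E)-vinyl iodides and leaves ketones untouched; the geometry of this alkene does not matter because it is relocated in step 5.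

**Step 4**
Reactants: 6 vinyl iodide; 7 acetaldehyde
Product: 8 (5S,7E)-9-hydroxy-5-(propan-2-yl)-5-(triethylsilyloxy)dec-7-en-2-one (both C9 epimers)
Conditions: CrCl2, NiCl2 (cat.), DMF, rt
Reagents that add atoms: acetaldehyde, CC=O
Why: Nozaki–Hiyama–Kishi coupling: the alkenylchromium species adds to the aldehyde and not to the methyl ketone; the new carbinol centre is removed in step 5, so both epimers are used.

**Step 5**
Reactants: 8 allylic alcohol
Product: 11 (5R,6E,8E)-5-(propan-2-yl)-5-(triethylsilyloxy)deca-6,8-dien-2-one, via allylic sulfenate 9 (not isolated), via allylic sulfoxide 10 (not isolated)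
Conditions: 2,4-(O2N)2C6H3SCl, Et3N, ClCH2CH2Cl, 0 °C; then 80 °C
Reagents that add atoms: none
Why: The sulfenate undergoes a [2,3]-sigmatropic shift (Mislow–Evans rearrangement in the sulfoxide-forming direction) that places sulfur on C6 and forms the E C7=C8 bond, and the sulfoxide syn-elimination can only take a C5 hydrogen, giving the E C5=C6 bond with the bulky C4 anti.

**Step 6**
Reactants: 11 dienyl methyl ketone; 12 1,1-dichloroethane
Product: 15 (6R,7E,9E)-3-chloro-3-methyl-6-(propan-2-yl)-6-(triethylsilyloxy)undeca-7,9-dien-2-one (both C3 epimers), via lithium alkoxide 13 (not isolated), via chloro-oxirane 14 (not isolated)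
Conditions: 12, n-BuLi, THF/Et2O/pentane, −100 °C; add 11; warm to rt
Reagents that add atoms: 1,1-dichloroethane, CC(Cl)Cl
Why: Carbenoid addition of 1,1-dichloroethyllithium to the ketone, closure of the β,β-dichloro alkoxide to the 2-chloro-oxirane and its 1,2-chlorine shift (known α-chloro ketone synthesis from 1,1-dichloroalkyllithiums) put chlorine on the former carbonyl carbon C1 and the carbonyl on the added carbon C10; the C1 centre is lost in step 7.

**Step 7**
Reactants: 15 α-chloro ketone
Product: 17 trans-fused (1S,4R,5R,8R)-4β-(triethylsilyloxy)dauc-6-en-10-one (1β-CH3, 8β-CH3, 4α-isopropyl, 5α-H), via oxyallyl cation 16 (not isolated)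
Conditions: Et3N, CF3CH2OH, high dilution, 0 °C to rt
Reagents that add atoms: none
Why: Triethylamine in the ionising solvent enolises the methyl ketone toward C9 and chloride leaves from tertiary C1, giving the 1,1-dialkyl oxyallyl cation 16, which adds across the s-cis (E,E)-diene in a (4+3) cycloaddition, either concerted or by C1–C5 bonding followed by C9–C8 closure. The closest known reaction type is the base-mediated intramolecular (4+3) cycloaddition of α-chloro ketones carrying a butadiene on a three-atom tether. The five-membered ring closes by attack of C1 on the proximal diene carbon C5 through C2–C3–C4 (5-exo with respect to C5=C6), and the seven-membered ring closes when the distal oxyallyl carbon C9 bonds to the diene terminus C8, all four diene carbons becoming ring members. C5 is controlled by the C4 centre: the diene reacts on the face that places the forming C1–C5 bond anti to isopropyl, so C6 ends cis to the smaller silyloxy group. C1 (methyl trans to H-5) is set by the extended arrangement of cation and diene across the tether, and C8 (methyl β) follows from the E geometry in a concerted event and is erased in step 11 in any case. The step needs trans over cis fusion and a single diene face; the quaternary C4 next to the diene and the constraint of the short tether should secure them, and high dilution keeps solvent capture of the cation behind ring closure.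

**Step 8**
Reactants: 17 hydroazulenone
Product: 18 6α,7α-epoxy-4β-(triethylsilyloxy)daucan-10-one
Conditions: mCPBA, NaHCO3, CH2Cl2, 0 °C
Reagents that add atoms: 3-chloroperbenzoic acid, OOC(=O)c1cccc(Cl)c1
Why: Prilezhaev epoxidation of the only alkene, expected on the α face anti to the C1 and C8 methyl groups and the C4 silyl ether, which fixes the C6–O bond α; the hindered ketone should be slower in Baeyer–Villiger oxidation.

**Step 9**
Reactants: 18 epoxy ketone
Product: 20 10-(tert-butyldimethylsilyloxy)-6α,7α-epoxy-4β-(triethylsilyloxy)dauc-9-ene, via lithium enolate 19 (not isolated)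
Conditions: LDA, THF, −78 °C; then t-BuMe2SiOTf, −78 °C
Reagents that add atoms: tert-butyldimethylsilyl trifluoromethanesulfonate, CC(C)(C)[Si](C)(C)OS(=O)(=O)C(F)(F)F
Why: Kinetic enolisation can only take a C9 hydrogen because C1 is quaternary, and O-silylation by the silyl triflate at −78 °C traps the enolate before it can attack the epoxide (silyl enol ether formation).

**Step 10**
Reactants: 20 silyl enol ether
Product: 22 10β-(tert-butyldimethylsilyloxy)-6α,7α-epoxy-4β-(triethylsilyloxy)daucan-9α-ol, via alkylborane 21 (not isolated)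
Conditions: BH3·THF, THF, 0 °C to rt; then 30% H2O2, aq. NaOH, 0 °C
Reagents that add atoms: hydrogen peroxide, OO
Why: Hydroboration of a silyl enol ether places boron on the carbon β to oxygen (C9) and hydrogen on C10 in a syn addition from the α face, anti to the methyls on C1 and C8, so the C10 silyloxy group ends β (cis to the C1 methyl); oxidation with retention gives the trans-2-silyloxy alcohol.

**Step 11**
Reactants: 22 hydroxy silyl ether
Product: 24 10β-(tert-butyldimethylsilyloxy)-6α-hydroxy-4β-(triethylsilyloxy)dauc-7-en-9-one, via epoxy ketone 23 (not isolated)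
Conditions: Dess–Martin periodinane, NaHCO3, CH2Cl2, 0 °C to rt; aq. Na2S2O3 wash; then DBU (cat.), CH2Cl2, 0 °C
Reagents that add atoms: none
Why: Dess–Martin oxidation gives the β,γ-epoxy ketone, and DBU removes the C8 hydrogen with E1cB opening of the epoxide to the conjugated γ-hydroxy enone; the C6–O bond is not broken, so its α configuration is kept.

**Step 12**
Reactants: 24 hydroxy enone; 25 benzoyl chloride
Product: 26 6α-benzoyloxy-10β-(tert-butyldimethylsilyloxy)-4β-(triethylsilyloxy)dauc-7-en-9-one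
Conditions: pyridine, DMAP (cat.), CH2Cl2, 0 °C to rt
Reagents that add atoms: benzoyl chloride, O=C(Cl)c1ccccc1
Why: DMAP-catalysed acylation of the only free hydroxyl (secondary, allylic), the C4 and C10 oxygens being silylated.

**Step 13**
Reactants: 26 bis-silyl ether
Product: 27 (3R,3aS,4S,8R,8aS)-3,8-dihydroxy-6,8a-dimethyl-7-oxo-3-(propan-2-yl)-1,2,3,3a,4,7,8,8a-octahydroazulen-4-yl benzoate
Conditions: 48% aq. HF, MeCN, 0 °C to rt
Reagents that add atoms: none
Why: Acidic fluoride cleaves both silyl ethers (desilylation) without the benzoate migration or α-ketol epimerisation that basic fluoride could cause.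

**Compound list**
1 | (S)-terpinen-4-ol | CC1=CC[C@](O)(C(C)C)CC1 | starting material
2 | triethyl{[(1S)-4-methyl-1-(propan-2-yl)cyclohex-3-en-1-yl]oxy}silane | CC1=CC[C@](O[Si](CC)(CC)CC)(C(C)C)CC1 | intermediate
3 | secondary ozonide (1,2,4-trioxolane) of 2 | CC12CC[C@@](O[Si](CC)(CC)CC)(C(C)C)CC(OO1)O2 | intermediate
4 | (3S)-6-oxo-3-(propan-2-yl)-3-(triethylsilyloxy)heptanal | CC(=O)CC[C@@](O[Si](CC)(CC)CC)(C(C)C)CC=O | intermediate
5 | iodoform | IC(I)I | starting material
6 | (5S,7E)-8-iodo-5-(propan-2-yl)-5-(triethylsilyloxy)oct-7-en-2-one | CC(=O)CC[C@@](O[Si](CC)(CC)CC)(C(C)C)C/C=C/I | intermediate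
7 | acetaldehyde | CC=O | starting material
8 | (5S,7E)-9-hydroxy-5-(propan-2-yl)-5-(triethylsilyloxy)dec-7-en-2-one | CC(=O)CC[C@@](O[Si](CC)(CC)CC)(C(C)C)C/C=C/C(C)O | intermediate
9 | 2,4-dinitrobenzenesulfenate ester of 8 | CC(=O)CC[C@@](O[Si](CC)(CC)CC)(C(C)C)C/C=C/C(C)OSc1ccc(cc1[N+](=O)[O-])[N+](=O)[O-] | intermediate
10 | (5S,8E)-7-[(2,4-dinitrophenyl)sulfinyl]-5-(propan-2-yl)-5-(triethylsilyloxy)dec-8-en-2-one | CC(=O)CC[C@@](O[Si](CC)(CC)CC)(C(C)C)CC(/C=C/C)S(=O)c1ccc(cc1[N+](=O)[O-])[N+](=O)[O-] | intermediate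
11 | (5R,6E,8E)-5-(propan-2-yl)-5-(triethylsilyloxy)deca-6,8-dien-2-one | CC(=O)CC[C@@](O[Si](CC)(CC)CC)(C(C)C)/C=C/C=C/C | intermediate
12 | 1,1-dichloroethane | CC(Cl)Cl | starting material
13 | lithium (6R,7E,9E)-2,2-dichloro-3-methyl-6-(propan-2-yl)-6-(triethylsilyloxy)undeca-7,9-dien-3-olate | [Li+].[O-]C(C)(CC[C@@](O[Si](CC)(CC)CC)(C(C)C)/C=C/C=C/C)C(C)(Cl)Cl | intermediate
14 | 2-chloro-2,3-dimethyl-3-[(3R,4E,6E)-3-(propan-2-yl)-3-(triethylsilyloxy)octa-4,6-dien-1-yl]oxirane | CC1(Cl)OC1(C)CC[C@@](O[Si](CC)(CC)CC)(C(C)C)/C=C/C=C/C | intermediate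
15 | (6R,7E,9E)-3-chloro-3-methyl-6-(propan-2-yl)-6-(triethylsilyloxy)undeca-7,9-dien-2-one | CC(=O)C(C)(Cl)CC[C@@](O[Si](CC)(CC)CC)(C(C)C)/C=C/C=C/C | intermediate
16 | oxyallyl cation (zwitterion) from 15 | C=C([O-])[C+](C)CC[C@@](O[Si](CC)(CC)CC)(C(C)C)/C=C/C=C/C | intermediate
17 | (1S,4R,5R,8R)-4β-(triethylsilyloxy)dauc-6-en-10-one, trans-fused | C[C@H]1C=C[C@@H]2[C@](C)(CC[C@@]2(O[Si](CC)(CC)CC)C(C)C)C(=O)C1 | intermediate
18 | 6α,7α-epoxy-4β-(triethylsilyloxy)daucan-10-one | C[C@H]1[C@@H]2O[C@@H]2[C@@H]3[C@](C)(CC[C@@]3(O[Si](CC)(CC)CC)C(C)C)C(=O)C1 | intermediate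
19 | lithium C9=C10 enolate of 18 | [Li+].C[C@H]1[C@@H]2O[C@@H]2[C@@H]3[C@](C)(CC[C@@]3(O[Si](CC)(CC)CC)C(C)C)C([O-])=C1 | intermediate
20 | 10-(tert-butyldimethylsilyloxy)-6α,7α-epoxy-4β-(triethylsilyloxy)dauc-9-ene | C[C@H]1[C@@H]2O[C@@H]2[C@@H]3[C@](C)(CC[C@@]3(O[Si](CC)(CC)CC)C(C)C)C(O[Si](C)(C)C(C)(C)C)=C1 | intermediate
21 | 9α-boryl-10β-(tert-butyldimethylsilyloxy)-6α,7α-epoxy-4β-(triethylsilyloxy)daucane | C[C@H]1[C@@H]2O[C@@H]2[C@@H]3[C@](C)(CC[C@@]3(O[Si](CC)(CC)CC)C(C)C)[C@@H](O[Si](C)(C)C(C)(C)C)[C@@H]1B | intermediate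
22 | 10β-(tert-butyldimethylsilyloxy)-6α,7α-epoxy-4β-(triethylsilyloxy)daucan-9α-ol | C[C@H]1[C@@H]2O[C@@H]2[C@@H]3[C@](C)(CC[C@@]3(O[Si](CC)(CC)CC)C(C)C)[C@@H](O[Si](C)(C)C(C)(C)C)[C@@H]1O | intermediate
23 | 10β-(tert-butyldimethylsilyloxy)-6α,7α-epoxy-4β-(triethylsilyloxy)daucan-9-one | C[C@H]1[C@@H]2O[C@@H]2[C@@H]3[C@](C)(CC[C@@]3(O[Si](CC)(CC)CC)C(C)C)[C@@H](O[Si](C)(C)C(C)(C)C)C1=O | intermediate
24 | 10β-(tert-butyldimethylsilyloxy)-6α-hydroxy-4β-(triethylsilyloxy)dauc-7-en-9-one | CC1=C[C@H](O)[C@@H]2[C@](C)(CC[C@@]2(O[Si](CC)(CC)CC)C(C)C)[C@@H](O[Si](C)(C)C(C)(C)C)C1=O | intermediate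
25 | benzoyl chloride | O=C(Cl)c1ccccc1 | starting material
26 | 6α-benzoyloxy-10β-(tert-butyldimethylsilyloxy)-4β-(triethylsilyloxy)dauc-7-en-9-one | CC1=C[C@H](OC(=O)c2ccccc2)[C@@H]2[C@](C)(CC[C@@]2(O[Si](CC)(CC)CC)C(C)C)[C@@H](O[Si](C)(C)C(C)(C)C)C1=O | intermediate
27 | 6α-benzoyloxy-4β,10β-dihydroxydauc-7-en-9-one, (1S,4R,5S,6S,10R) | CC1=C[C@H](OC(=O)c2ccccc2)[C@@H]2[C@](C)(CC[C@@]2(O)C(C)C)[C@@H](O)C1=O | target

**Step count and risks**
Total steps: 13. Longest linear sequence: 13 steps, from 1 to 27.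

Most likely to fail:

1. Step 7. The cation may be captured by trifluoroethoxide or contract by the Favorskii path before the tethered diene reaches it, and the extended (trans-fused) mode may not be preferred strongly enough at room temperature. The fallback changes the cation precursor and sets out from 11, returning at 17. 1-Ethoxyvinyllithium (ethyl vinyl ether, t-BuLi, THF) adds to ketone 11 to give the tertiary 2-ethoxyallylic alcohol F1. Tf2O and 2,6-lutidine in CH2Cl2 at −78 °C ionise it to the 2-ethoxyallyl cation F2 in a non-nucleophilic medium. The same C1–C5/C8–C9 ring closure (known for alkoxyallyl cations made from allylic alcohols) gives the ethyl enol ether F3, and dilute aqueous acid on work-up hydrolyses it to 17.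

2. Step 6. The basic carbenoid may enolise the methyl ketone instead of adding, it decomposes above about −100 °C, and the chloro-oxirane may rearrange incompletely. The fallback builds the chloride by enol ether chlorination and sets out from 11, returning at 15. Van Leusen reductive cyanation (TosMIC, t-BuOK, DME/EtOH) gives the nitrile F4. MeLi followed by aqueous NH4Cl gives the α-methyl ketone F5. Me3SiCl/Et3N in DMF at 80 °C gives mainly the more substituted trimethylsilyl enol ether F6, and NCS in THF at 0 °C converts it to 15. The minor enol ether gives the chloromethyl ketone, which leads to the same cation 16 in step 7.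

3. Step 8. Facial selectivity may be poor, with the peracid attacking the β face of C6=C7 and giving the wrong C6 configuration. The fallback sets C6 by inversion at the end; it sets out from 17 and returns at 26. The β-epoxide F7 is taken through the conditions of steps 9–11: lithium enolate F8, silyl enol ether F9, alkylborane F10, alcohol F11, epoxy ketone F12, and finally the 6β-hydroxy enone F13. Mitsunobu esterification of F13 with benzoic acid (PPh3, DIAD, THF) inverts C6 and gives the 6α-benzoate 26 directly.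

**Further compounds**
F1 | step 7 | (6R,7E,9E)-2-ethoxy-3-methyl-6-(propan-2-yl)-6-(triethylsilyloxy)undeca-1,7,9-trien-3-ol | CCOC(=C)C(C)(O)CC[C@@](O[Si](CC)(CC)CC)(C(C)C)/C=C/C=C/C
F2 | step 7 | 2-ethoxyallyl cation from F1 | CCOC(=C)[C+](C)CC[C@@](O[Si](CC)(CC)CC)(C(C)C)/C=C/C=C/C
F3 | step 7 | 10-ethoxy-4β-(triethylsilyloxy)dauca-6,9-diene (ethyl enol ether of 17) | C[C@H]1C=C[C@@H]2[C@](C)(CC[C@@]2(O[Si](CC)(CC)CC)C(C)C)C(OCC)=C1
F4 | step 6 | (5R,6E,8E)-2-methyl-5-(propan-2-yl)-5-(triethylsilyloxy)deca-6,8-dienenitrile | N#CC(C)CC[C@@](O[Si](CC)(CC)CC)(C(C)C)/C=C/C=C/C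
F5 | step 6 | (6R,7E,9E)-3-methyl-6-(propan-2-yl)-6-(triethylsilyloxy)undeca-7,9-dien-2-one | CC(=O)C(C)CC[C@@](O[Si](CC)(CC)CC)(C(C)C)/C=C/C=C/C
F6 | step 6 | (6R,7E,9E)-3-methyl-6-(propan-2-yl)-6-(triethylsilyloxy)-2-(trimethylsilyloxy)undeca-2,7,9-triene | CC(O[Si](C)(C)C)=C(C)CC[C@@](O[Si](CC)(CC)CC)(C(C)C)/C=C/C=C/C
F7 | step 8 | 6β,7β-epoxy-4β-(triethylsilyloxy)daucan-10-one | C[C@H]1[C@H]2O[C@H]2[C@@H]3[C@](C)(CC[C@@]3(O[Si](CC)(CC)CC)C(C)C)C(=O)C1
F8 | step 8 | lithium C9=C10 enolate of F7 | [Li+].C[C@H]1[C@H]2O[C@H]2[C@@H]3[C@](C)(CC[C@@]3(O[Si](CC)(CC)CC)C(C)C)C([O-])=C1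
F9 | step 8 | 10-(tert-butyldimethylsilyloxy)-6β,7β-epoxy-4β-(triethylsilyloxy)dauc-9-ene | C[C@H]1[C@H]2O[C@H]2[C@@H]3[C@](C)(CC[C@@]3(O[Si](CC)(CC)CC)C(C)C)C(O[Si](C)(C)C(C)(C)C)=C1
F10 | step 8 | 9α-boryl-10β-(tert-butyldimethylsilyloxy)-6β,7β-epoxy-4β-(triethylsilyloxy)daucane | C[C@H]1[C@H]2O[C@H]2[C@@H]3[C@](C)(CC[C@@]3(O[Si](CC)(CC)CC)C(C)C)[C@@H](O[Si](C)(C)C(C)(C)C)[C@@H]1B
F11 | step 8 | 10β-(tert-butyldimethylsilyloxy)-6β,7β-epoxy-4β-(triethylsilyloxy)daucan-9α-ol | C[C@H]1[C@H]2O[C@H]2[C@@H]3[C@](C)(CC[C@@]3(O[Si](CC)(CC)CC)C(C)C)[C@@H](O[Si](C)(C)C(C)(C)C)[C@@H]1O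
F12 | step 8 | 10β-(tert-butyldimethylsilyloxy)-6β,7β-epoxy-4β-(triethylsilyloxy)daucan-9-one | C[C@H]1[C@H]2O[C@H]2[C@@H]3[C@](C)(CC[C@@]3(O[Si](CC)(CC)CC)C(C)C)[C@@H](O[Si](C)(C)C(C)(C)C)C1=O
F13 | step 8 | 10β-(tert-butyldimethylsilyloxy)-6β-hydroxy-4β-(triethylsilyloxy)dauc-7-en-9-one | CC1=C[C@@H](O)[C@@H]2[C@](C)(CC[C@@]2(O[Si](CC)(CC)CC)C(C)C)[C@@H](O[Si](C)(C)C(C)(C)C)C1=O
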